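**Retrosynthetic overview**

- Target ⇐ 2-(2-hydroxyalkyl)-6-methoxy-1,4-benzoquinone: both carbonyls are reduced 1,2 in one flask, with acetylation between the two hydride additions (sets the acetoxy carbinol first, then the cis hydroxy carbinol).
- Quinone ⇐ 4-hydroxy-2-methoxy-6-alkylbenzoic acid: the polyketide carboxyl is kept and used as the para leaving group that marks the carbon to be oxygenated (decarboxylative oxidation).
- Benzoic acid (the only ring) ⇐ open-chain C22 tetraketide by C2–C7 aldol condensation and aromatisation; the chain is assembled in the same flask from a C6 triketide pyrone and a C16 (R)-3-hydroxyacyl unit.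
- (R)-3-Hydroxy ester ⇐ β-keto ester (asymmetric hydrogenation) ⇐ tetradecanoyl chloride + Meldrum's acid.
- Ring order: one carbocycle, formed in step 3; steps 4 and 5 only change its oxidation level.

Assumption: 4-methoxy-6-methyl-2H-pyran-2-one is bought, and Li[AlH(n-Bu)(i-Bu)2] is used as a stock solution; locants in the text follow the name of the compound under discussion.

**Route**

Step 1
Reactants: 1 tetradecanoyl chloride; 2 Meldrum's acid (2,2-dimethyl-1,3-dioxane-4,6-dione)
Product: 4 methyl 3-oxohexadecanoate, via acyl Meldrum's acid 3 (not isolated)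
Conditions: pyridine (2 equiv), CH2Cl2, 0 °C → rt; then MeOH, reflux
Reagents that add atoms: methanol, CO
Why: C-acylation of Meldrum's acid followed by methanolysis and decarboxylation of the acyl Meldrum's acid (Oikawa–Yonemitsu β-keto ester synthesis) is the standard two-carbon extension of an acid chloride and creates no stereocentre.

Step 2
Reactants: 4 methyl 3-oxohexadecanoate
Product: 5 methyl (3R)-3-hydroxyhexadecanoate
Conditions: H2 (50 atm), RuCl2[(R)-BINAP] (0.2 mol%), MeOH, 50 °C
Reagents that add atoms: none
Why: Noyori asymmetric hydrogenation of a β-keto ester, in which the (R)-BINAP–ruthenium catalyst hydrogenates the chelated keto ester from one face to give the (R)-3-hydroxy ester (≥98% ee expected, as for methyl acetoacetate and long-chain homologues); this sets the side-chain stereocentre.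

Step 3
Reactants: 5 methyl (3R)-3-hydroxyhexadecanoate; 6 4-methoxy-6-methyl-2H-pyran-2-one
Product: 10 4-hydroxy-6-[(2R)-2-hydroxypentadecyl]-2-methoxybenzoic acid, via lithiated pyrone 7 (not isolated), via keto-pyrone 8 (not isolated), via open-chain tetraketide 9 (not isolated)
Conditions: 6 (3.3 equiv), LiN(i-Pr)2 (3.3 equiv), THF, −78 °C; add 5, −78 → −30 °C; then 2 M aq. KOH, MeOH, 0 → 40 °C; cold 1 M HCl to pH 4, EtOAc
Reagents that add atoms: potassium hydroxide, [K+].[OH-]
Why: Lateral lithiation of the pyrone and Claisen condensation with the unprotected β-hydroxy ester (excess anion first deprotonates the hydroxyl, as in ester-enolate Claisen reactions on 3-hydroxy esters) builds the tetraketide, after which hydroxide opens the pyrone and the vinylogous enolate attacks the C7 ketone through C2 (biomimetic Harris-type polyketide C2–C7 aldol condensation) and the ring aromatises irreversibly with the methoxy group already ortho to the carboxyl; the carbinol centre is not touched because the C7 ketone sits as its C6 enolate, which blocks retro-aldol and β-elimination.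

Step 4
Reactants: 10 4-hydroxy-6-[(2R)-2-hydroxypentadecyl]-2-methoxybenzoic acid
Product: 11 2-[(2R)-2-hydroxypentadecyl]-6-methoxycyclohexa-2,5-diene-1,4-dione
Conditions: (KSO3)2NO (2.5 equiv), aq. KH2PO4/K2HPO4 (pH 7.5), acetone–H2O, 0 °C → rt
Reagents that add atoms: potassium nitrosodisulfonate (Fremy's salt), [K+].[K+].[O]N(S(=O)(=O)[O-])S(=O)(=O)[O-]
Why: Proposed new method: a Teuber oxidation in which the phenoxyl radical is captured by a second nitrosodisulfonate radical at the para carbon, ipso to the carboxylate, and the adduct fragments with loss of CO2 instead of a proton (closest known chemistry: Teuber oxidations of para-halo and para-alkoxy phenols that expel the para group, and enzymatic decarboxylative hydroxylation of 4-hydroxybenzoates); at pH 7.5 the acid is a carboxylate, so the side-chain hydroxyl cannot lactonise, and no stereocentre is affected.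

Step 5
Reactants: 11 2-[(2R)-2-hydroxypentadecyl]-6-methoxycyclohexa-2,5-diene-1,4-dione
Product: 14 (1S,4R)-6-[(2R)-2-acetoxypentadecyl]-4-hydroxy-2-methoxycyclohexa-2,5-dien-1-yl acetate, via bis-aluminate 12 (not isolated), via acetoxy dienone 13 (not isolated)
Conditions: Li[AlH(n-Bu)(i-Bu)2] (2.1 equiv), toluene–THF, −78 °C, 20 min; AcCl (2.1 equiv), −78 °C, 5 min; Li[AlH(n-Bu)(i-Bu)2] (1.2 equiv), −78 °C, 15 min; aq. NaHCO3/KNaC4H4O6
Reagents that add atoms: acetyl chloride, CC(=O)Cl
Why: Proposed new method: the first equivalent of aluminate hydride turns the side-chain hydroxyl into a bulky lithium alkoxyaluminate that carries no hydride, so Li+ bridges this oxygen and the C1 carbonyl (the more electrophilic one, not a vinylogous ester) in a seven-membered chelate with the tridecyl group pointing away, and the second equivalent attacks C1 from the face opposite the side chain to set the (S) carbinol (chelation-controlled 1,2-reduction with 1,4-induction; closest precedent: chelation-controlled reductions of β-alkoxy ketones), the charge-protected alkoxides are then acetylated by AcCl, and the short-lived 4-acetoxy dienone (a phenol keto tautomer, which needs acid or base to tautomerise) is reduced at once at the remaining carbonyl, chemoselectively over the acetates, by hydride adding anti to the C–OAc bond (electrostatic control known for 4-oxygenated cyclohexa-2,5-dienones) to give the cis (4R) alcohol.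

**Compound list**

1 | tetradecanoyl chloride | CCCCCCCCCCCCCC(=O)Cl | starting material
2 | Meldrum's acid (2,2-dimethyl-1,3-dioxane-4,6-dione) | CC1(C)OC(=O)CC(=O)O1 | starting material
3 | 5-(1-hydroxytetradecylidene)-2,2-dimethyl-1,3-dioxane-4,6-dione (acyl Meldrum's acid) | CCCCCCCCCCCCCC(O)=C1C(=O)OC(C)(C)OC1=O | intermediate (not isolated)
4 | methyl 3-oxohexadecanoate | CCCCCCCCCCCCCC(=O)CC(=O)OC | intermediate
5 | methyl (3R)-3-hydroxyhexadecanoate | CCCCCCCCCCCCC[C@H](CC(=O)OC)O | intermediate
6 | 4-methoxy-6-methyl-2H-pyran-2-one | CC1=CC(OC)=CC(=O)O1 | starting material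
7 | [(4-methoxy-2-oxo-2H-pyran-6-yl)methyl]lithium | [Li]CC1=CC(OC)=CC(=O)O1 | intermediate (not isolated)
8 | 6-[(4R)-4-hydroxy-2-oxoheptadecyl]-4-methoxy-2H-pyran-2-one (present as its dilithium salt) | CCCCCCCCCCCCC[C@H](CC(=O)CC1=CC(OC)=CC(=O)O1)O | intermediate (not isolated)
9 | (2E,9R)-9-hydroxy-3-methoxy-5,7-dioxodocos-2-enoic acid (present as its potassium salt) | OC(=O)/C=C(/OC)CC(=O)CC(=O)C[C@H](O)CCCCCCCCCCCCC | intermediate (not isolated)
10 | 4-hydroxy-6-[(2R)-2-hydroxypentadecyl]-2-methoxybenzoic acid | CCCCCCCCCCCCC[C@H](Cc1cc(O)cc(OC)c1C(=O)O)O | intermediate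
11 | 2-[(2R)-2-hydroxypentadecyl]-6-methoxycyclohexa-2,5-diene-1,4-dione | CCCCCCCCCCCCC[C@H](CC1=CC(=O)C=C(OC)C1=O)O | intermediate
12 | dilithium bis[butyl(diisobutyl)aluminate] of (4S)-4-hydroxy-5-[(2R)-2-hydroxypentadecyl]-3-methoxycyclohexa-2,5-dien-1-one (both oxygens bound to Al) | [Li+].[Li+].CCCCCCCCCCCCC[C@H](CC1=CC(=O)C=C(OC)[C@H]1O[Al-](CCCC)(CC(C)C)CC(C)C)O[Al-](CCCC)(CC(C)C)CC(C)C | intermediate (not isolated)
13 | (1S)-6-[(2R)-2-acetoxypentadecyl]-2-methoxy-4-oxocyclohexa-2,5-dien-1-yl acetate | CCCCCCCCCCCCC[C@H](CC1=CC(=O)C=C(OC)[C@H]1OC(C)=O)OC(C)=O | intermediate (not isolated)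
14 | (1S,4R)-6-[(2R)-2-acetoxypentadecyl]-4-hydroxy-2-methoxycyclohexa-2,5-dien-1-yl acetate | CCCCCCCCCCCCC[C@H](CC1=C[C@@H](O)C=C(OC)[C@H]1OC(C)=O)OC(C)=O | target

**Step count and risks**

Total step count: 5. Longest linear sequence: 5 steps (1 → 4 → 5 → 10 → 11 → 14).

Steps most likely to fail, with fallbacks:

Step 5 is the weakest. The neutral acetoxy dienone 13 can aromatise to a hydroquinone acetate, and the 1,4-induction from the side chain is a model-based prediction, not precedent. The fallback sets out from 11 and comes back at 14. Reduce both carbonyls with 3.3 equiv of the same aluminate hydride at −78 °C, so that every oxygen stays an alkoxide and no neutral 4-acyloxy dienone is formed, and isolate the triol (1S,4R)-6-[(2R)-2-hydroxypentadecyl]-2-methoxycyclohexa-2,5-diene-1,4-diol F1. Silylate its least hindered hydroxyl, the C4 carbinol flanked by two CH groups, with t-BuPh2SiCl and imidazole at −40 °C to give the C4 tert-butyldiphenylsilyl ether F2. Acetylate the two remaining hydroxyls (Ac2O, DMAP, Et3N) to the silyl-protected diacetate F3, and remove the silyl group with Bu4NF buffered with AcOH to reach 14.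

Step 4 may fail because the bulky nitroxide can attack ortho to the phenol instead of ipso to the carboxylate. Any 3,4-dihydroisocoumarin formed from 10 on standing must first be reopened with dilute aq. KOH. The fallback sets out from 10 and comes back at 11. Heat the potassium salt of 10 in aqueous KH2PO4 buffer (pH 6, 90 °C), where ipso-protonation para to the phenoxide causes protodecarboxylation and the carboxylate cannot lactonise, to give 5-[(2R)-2-hydroxypentadecyl]-3-methoxyphenol F4. Then oxidise F4 at its free para position with (KSO3)2NO, the classical Teuber oxidation used for 2-methoxy-6-alkylbenzoquinones, to 11.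

Step 3 may fail at the Claisen condensation on the unprotected hydroxy ester, or through side reactions of the free β-hydroxy ketone in base. The fallback sets out from 5 and comes back at 10. Protect 5 with t-BuMe2SiCl and imidazole as methyl (3R)-3-[(tert-butyldimethylsilyl)oxy]hexadecanoate F5. Acylate 7 with F5 and isolate the silyl-protected keto-pyrone F6. Cyclise F6 separately with aq. KOH/MeOH to the silyl-protected benzoic acid F7, and remove the silyl group with Bu4NF to return to 10.

**Further compounds**

F1 | step 5 | (1S,4R)-6-[(2R)-2-hydroxypentadecyl]-2-methoxycyclohexa-2,5-diene-1,4-diol | CCCCCCCCCCCCC[C@H](CC1=C[C@@H](O)C=C(OC)[C@H]1O)O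
F2 | step 5 | (1S,4R)-4-[(tert-butyldiphenylsilyl)oxy]-6-[(2R)-2-hydroxypentadecyl]-2-methoxycyclohexa-2,5-dien-1-ol | CCCCCCCCCCCCC[C@H](CC1=C[C@@H](O[Si](c2ccccc2)(c2ccccc2)C(C)(C)C)C=C(OC)[C@H]1O)O
F3 | step 5 | (1S,4R)-6-[(2R)-2-acetoxypentadecyl]-4-[(tert-butyldiphenylsilyl)oxy]-2-methoxycyclohexa-2,5-dien-1-yl acetate | CCCCCCCCCCCCC[C@H](CC1=C[C@@H](O[Si](c2ccccc2)(c2ccccc2)C(C)(C)C)C=C(OC)[C@H]1OC(C)=O)OC(C)=O
F4 | step 4 | 5-[(2R)-2-hydroxypentadecyl]-3-methoxyphenol | CCCCCCCCCCCCC[C@H](Cc1cc(O)cc(OC)c1)O
F5 | step 3 | methyl (3R)-3-[(tert-butyldimethylsilyl)oxy]hexadecanoate | CCCCCCCCCCCCC[C@H](CC(=O)OC)O[Si](C)(C)C(C)(C)C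
F6 | step 3 | 6-[(4R)-4-[(tert-butyldimethylsilyl)oxy]-2-oxoheptadecyl]-4-methoxy-2H-pyran-2-one | CCCCCCCCCCCCC[C@H](CC(=O)CC1=CC(OC)=CC(=O)O1)O[Si](C)(C)C(C)(C)C
F7 | step 3 | 6-[(2R)-2-[(tert-butyldimethylsilyl)oxy]pentadecyl]-4-hydroxy-2-methoxybenzoic acid | CCCCCCCCCCCCC[C@H](Cc1cc(O)cc(OC)c1C(=O)O)O[Si](C)(C)C(C)(C)C
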